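Readings and results are calculated for an exercise; noise was put on by code.

As the chemist who had to charge the next pair of flasks, I wanted to know whether a second catalyst loading was worth a run, or whether the excess of right-handed substrate would come out the same.

in all of them: left-handed substrate 0.74 M; right-handed substrate 0.74 M; partner 0.814 M
- east: free catalyst 21 mM; run made earlier
- north: free catalyst 68 mM; run made earlier
- maple: free catalyst 19 mM; time 2.5 h
- larch: free catalyst 60 mM; time 2.5 h

| run | time / min | right-handed substrate / % | left-handed substrate / % |
|---|---|---|---|
| east | 10.0 | 42.1 | 34.3 |
| east | 20.0 | 39.8 | 30.5 |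
| east | 30.0 | 38.3 | 28.2 |
| east | 40.0 | 36.7 | 27.6 |
| east | 50.0 | 36.9 | 26.0 |
| east | 60.0 | 36.4 | 25.4 |
| east | 80.0 | 36.8 | 25.5 |
| north | 4.00 | 38.9 | 29.5 |
| north | 12.0 | 35.1 | 22.8 |
| north | 20.0 | 33.9 | 20.2 |
| north | 30.0 | 33.0 | 19.8 |
| north | 50.0 | 32.9 | 18.7 |
| north | 60.0 | 32.7 | 19.6 |
| north | 80.0 | 32.7 | 19.0 |

(readings scatter by 0.5 percentage points)

- free catalyst is single-handed; left-handed substrate and right-handed substrate are mirror images of each other, charged as a racemate, each of them at the stated concentration
- an excess is below zero if the other one leads

* the flask that ends with the higher excess of right-handed substrate over left-handed substrate among what is left of the two, or "neither" when 2 percentage points or less lies between them (maple / larch / neither)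
* excess of right-handed substrate over left-handed substrate among what is left of the two at the end, maple
* excess of right-handed substrate over left-handed substrate among what is left of the two at the end, larch

Let r and l be the fractions of right-handed and left-handed substrate left of their own charge, and take ln l / ln r at the last reading of each run:

east, with 21 mM of free catalyst: 2.20
north, with 68 mM of free catalyst: 2.28
mean: s = 2.24

This s is the selectivity factor, the ratio ln l / ln r, read through a scatter of 0.5 percentage points. The two readings lie close together despite the different loadings, so I took s as fixed at these charges. Then l = r^s, and the excess e = (r − l)/(r + l) depends on r: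

east, r = 73.6%: e = 18.7%
north, r = 65.4%: e = 25.7%

The gap of 7.0 points is wider than the margin of 2 points, so I ran both loadings. Right-handed substrate in east stood at 36.4% after 60.0 min and 36.8% after 80.0 min, so I kept 2.5 h. Maple holds less catalyst than east and larch less than north, so I expected each slightly below my figure.

The forecast named larch, with 17.4% (16.2% to 18.6%) for maple and 25.6% (24% to 27%) for larch. One of its grounds was this: “The stall level depends on catalyst loading, so the catalyst is dying.”

The flasks gave 17.7% for maple and 24.3% for larch, so larch led.

    free catalyst ⇌ dormant form (K = 1.19, k = 0.00326 s⁻¹)
    partner + free catalyst + right-handed substrate → free catalyst + right-handed product (k = 0.0427 M⁻² s⁻¹)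
    2 free catalyst → spent catalyst (k = 0.00875 M⁻¹ s⁻¹)
    partner → decomposed reagent (k = 3.16 × 10⁻⁴ s⁻¹)
    partner + free catalyst + left-handed substrate → free catalyst + left-handed product (k = 0.0919 M⁻² s⁻¹)

Maple ended with r = 73% and l = 51%, so its ratio of logarithms is 2.14. A neighbouring flask, maple with 2.0 M of partner, ended with r = 37%. My s turns that into l = 10.9% and e = 54.9%. That neighbour in fact held l = 12% and ended at an excess of 51.6%.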